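**Assumptions.** The target has no stereocenters (the prenyl alkene has two identical methyls and the chromene alkene is in a ring), so "single enantiomer" is trivially satisfied and every intermediate is achiral. I take the reported 1,3-diketone tautomer as the target. In step 5, the linear chromene is the major regioisomer and is separated from the angular isomer by chromatography.

## Retrosynthetic overview
1. The 1,3-diketone is disconnected by Baker–Venkataraman (BV) rearrangement into an aryl ester, which comes from the ring-A 2-hydroxyacetophenone (chromene already present) and the ring-B acid chloride.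
2. The ring-A 2,2-dimethylchromene is built from 2,4-dihydroxyacetophenone and prenal (phenol–enal condensation, then 6π-oxa-electrocyclization).
3. The ring-B prenyl group is installed by a proposed boron-templated ortho-C–H prenylation of methyl 4-hydroxybenzoate with 2-methylbut-3-en-2-ol.
4. Order of bond and ring formation: the aryl C–prenyl bond, then the chromene ring (separate branch), then the aryl ester, then the diketone C–C bond, then the MOM removal.

## Forward route

**Step 1**
Reactants: 1 methyl 4-hydroxybenzoate; 2 2-methylbut-3-en-2-ol
Product: 3 methyl 4-hydroxy-3-(3-methylbut-2-en-1-yl)benzoate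
Conditions: PhB(OH)2 (1 equiv), 4 Å MS, toluene, sealed tube, 110 °C, 24 h; then aq. NaHCO3 workup. Use 1 (1.5 equiv) and 2 (1 equiv) to limit bis-prenylation.
Reagents that add atoms: none (the prenyl fragment comes from reactant 2; boron is removed on workup)
Why: Proposed new method: the phenol and the tertiary allylic alcohol exchange onto boron to form the mixed ester PhB(OAr)(OCMe2CH=CH2), and an eight-membered chair-like SN2′ allyl transfer (ortho-C attacks the vinyl CH2 as the C–O bond breaks) delivers the normal (not reverse) prenyl group only at the ortho carbon, giving a dehydrative C–H prenylation. It is closest to Casiraghi/Lee-type boronate-templated ortho functionalization of phenols and to boronic acid-catalysed allylic alcohol Friedel–Crafts reactions, but it is untested on electron-poor para-acyl phenols with tertiary allylic alcohols as a concerted SN2′ template. No stereocenter is formed.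

**Step 2**
Reactants: 3; 4 chloromethyl methyl ether
Product: 5 methyl 4-(methoxymethoxy)-3-(3-methylbut-2-en-1-yl)benzoate
Conditions: MOMCl (1.5 equiv), i-Pr2NEt (2 equiv), CH2Cl2, 0 °C → rt, 4 h
Reagents that add atoms: chloromethyl methyl ether, COCCl (adds CH2OCH3)
Why: Standard phenol MOM protection, giving a base-stable group for the later BV step; no stereocenter.

**Step 3**
Reactants: 5; water (from LiOH)
Product: 6 4-(methoxymethoxy)-3-(3-methylbut-2-en-1-yl)benzoic acid
Conditions: LiOH·H2O (3 equiv), THF/MeOH/H2O (3:1:1), rt, 12 h; then careful acidification with aq. NaH2PO4 to pH 4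
Reagents that add atoms: water/hydroxide, O (the new acid OH)
Why: Saponification of the methyl ester; the MOM acetal and the prenyl alkene are base-stable, and the mild pH-4 quench protects the MOM group.

**Step 4**
Reactants: 6; 7 1-chloro-N,N,2-trimethylprop-1-en-1-amine (Ghosez reagent)
Product: 8 4-(methoxymethoxy)-3-(3-methylbut-2-en-1-yl)benzoyl chloride
Conditions: Ghosez reagent (1.2 equiv), CH2Cl2, 0 °C → rt, 1 h; concentrate and use directly
Reagents that add atoms: Ghosez reagent, CC(C)=C(Cl)N(C)C (adds Cl)
Why: It converts the acid to the acid chloride under neutral, HCl-free conditions, so the MOM acetal and the prenyl alkene survive.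

**Step 5**
Reactants: 9 2,4-dihydroxyacetophenone; 10 3-methylbut-2-enal (prenal)
Product: 11 1-(7-hydroxy-2,2-dimethyl-2H-chromen-6-yl)ethan-1-one
Conditions: prenal (2 equiv), pyridine, 115–120 °C, sealed tube, 24 h; chromatographic separation of the angular isomer
Reagents that add atoms: none (prenal is the reactant)
Why: Phenol–enal condensation gives an ortho-quinone methide dienol that undergoes 6π-oxa-electrocyclization; the chromene ring forms at C5, ortho to the 4-OH, and no stereocenter is formed.

**Step 6**
Reactants: 11; 8
Product: 12 6-acetyl-2,2-dimethyl-2H-chromen-7-yl 4-(methoxymethoxy)-3-(3-methylbut-2-en-1-yl)benzoate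
Conditions: 8 (1.2 equiv), Et3N (3 equiv), DMAP (0.1 equiv), CH2Cl2, 0 °C → rt, 6 h
Reagents that add atoms: none (the acyl group comes from reactant 8)
Why: Schotten–Baumann-type O-acylation of the H-bonded phenol with a reactive acid chloride; no stereocenter.

**Step 7**
Reactants: 12
Product: 13 1-[7-hydroxy-2,2-dimethyl-2H-chromen-6-yl]-3-[4-(methoxymethoxy)-3-(3-methylbut-2-en-1-yl)phenyl]propane-1,3-dione
Conditions: LiHMDS (3 equiv), THF, −78 °C → 0 °C, 3 h; quench with aq. NH4Cl/AcOH
Reagents that add atoms: none (H+ only at quench)
Why: Baker–Venkataraman rearrangement: the acetyl enolate attacks the neighbouring aryl ester through a six-membered transition state, transferring the aroyl group and releasing the phenoxide; no stereocenter is formed and the MOM group, prenyl alkene and chromene are base-stable.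

**Step 8**
Reactants: 13
Product: 14 Glyinflanin C
Conditions: ZnBr2 (3 equiv), n-PrSH (6 equiv), CH2Cl2, 0 °C → rt, 20 min
Reagents that add atoms: none
Why: Mild Lewis-acid/thiol cleavage of the aryl MOM ether, chosen because it is fast enough to spare the acid-sensitive chromene, prenyl and diketone groups; no stereocenter is involved.

## Compound list
1 | methyl 4-hydroxybenzoate | COC(=O)c1ccc(O)cc1 | starting material
2 | 2-methylbut-3-en-2-ol | CC(C)(O)C=C | starting material
3 | methyl 4-hydroxy-3-prenylbenzoate | COC(=O)c1ccc(O)c(CC=C(C)C)c1 | intermediate
4 | chloromethyl methyl ether | COCCl | starting material (reagent)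
5 | methyl 4-(MOMO)-3-prenylbenzoate | COC(=O)c1ccc(OCOC)c(CC=C(C)C)c1 | intermediate
6 | 4-(MOMO)-3-prenylbenzoic acid | OC(=O)c1ccc(OCOC)c(CC=C(C)C)c1 | intermediate
7 | Ghosez reagent | CC(C)=C(Cl)N(C)C | starting material (reagent)
8 | 4-(MOMO)-3-prenylbenzoyl chloride | ClC(=O)c1ccc(OCOC)c(CC=C(C)C)c1 | intermediate
9 | 2,4-dihydroxyacetophenone | CC(=O)c1ccc(O)cc1O | starting material
10 | 3-methylbut-2-enal | CC(C)=CC=O | starting material
11 | 1-(7-hydroxy-2,2-dimethyl-2H-chromen-6-yl)ethanone | CC(=O)c1cc2c(cc1O)OC(C)(C)C=C2 | intermediate
12 | chromenyl aryl ester | CC(=O)c1cc2c(cc1OC(=O)c1ccc(OCOC)c(CC=C(C)C)c1)OC(C)(C)C=C2 | intermediate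
13 | MOM-protected diketone | COCOc1ccc(cc1CC=C(C)C)C(=O)CC(=O)c1cc2c(cc1O)OC(C)(C)C=C2 | intermediate
14 | Glyinflanin C | CC(C)=CCc1cc(C(=O)CC(=O)c2cc3c(cc2O)OC(C)(C)C=C3)ccc1O | target

**Total step count:** 8 steps (ring-B branch of 4 steps, ring-A branch of 1 step, then 3 steps after they join).
**Longest linear sequence:** 7 steps (1 → 2 → 3 → 4 → 6 → 7 → 8).

## Three steps most likely to fail
1. **Step 1 (the proposed new boron-templated ortho-prenylation).** The risks are low reactivity of the electron-poor phenol, O-prenylation, bis-prenylation, or cyclization to chromans.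
   *Fallback:* Known chemistry. O-allylate 1, do a thermal Claisen rearrangement to methyl 3-allyl-4-hydroxybenzoate, then cross-metathesis with 2-methylbut-2-ene (Hoveyda–Grubbs II) to give 3.
2. **Step 5 (regioselectivity of the pyridine chromenylation).** Angular versus linear closure may give a poor ratio.
   *Fallback:* Change the ring-forming mechanism. Do 4-O-propargylation with 3-chloro-3-methylbut-1-yne (K2CO3, KI, CuCl), then a propargyl Claisen/6π cyclization (PhNEt2, heat), which has different regiochemical control, and separate the isomers.
3. **Step 7 (Baker–Venkataraman rearrangement).** The electron-rich aroyl ester may acylate slowly, or the chromene may suffer side reactions with LiHMDS.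
   *Fallback:* Skip the aryl ester. Do a direct Claisen condensation of the ketone 11 (as its dianion, NaH, THF/DMF) with methyl ester 5.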